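**Retrosynthetic overview**

1. Target 18 has twofold rotational symmetry. Each half is a quinolizidin-2-one with ring A = N5, C4, C3 (methyl), C2 (ketone), C1, C9a and ring B = N5, C6–C9, C9a; the 16-membered carbocycle runs C9a–C1–(CH2)5 (Ca–Ce)–C9'–C9a'–C1'–(CH2)5–C9.
2. Feature on which the route rests: these 16 ring carbons are the head-to-tail dimer of a 3-substituted cyclooctene, and the two alkenes of that dimer are C9a=C1 and C9a'=C1'. Each needs N5 on C9a and the acyl carbon C2 on C1, added anti across an E alkene, with nitrogen tethered to C9 through C8–C7–C6.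
3. Rings A (last): the N5–C4 bonds by 6-endo aza-Michael addition of each piperidine nitrogen to an isopropenyl ketone made from a C1 methyl ester; C1 and C3 settle by enolisation.
4. Rings B (key): both N5–C9a and both C1–C2 bonds by twofold palladium-catalysed aminocarbonylation of the macrocyclic (E,E)-diene bis(sulfonamide) 10. The sulfonyl group is 2-nitrobenzenesulfonyl, which thiolate removes beside the esters; a tosyl group would need reducing conditions that the esters do not survive.
5. Macrocycle (first): 10 by ring-opening/ring-closing metathesis dimerisation of (S)-3-substituted cyclooctene 9, made from cyclooctene by allylic bromination and copper-catalysed asymmetric allylic alkylation. Ring order: macrocycle, two rings B, two rings A.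

Key step: step 7

Assumption: the locants of the quinolizidinone halves of 18 (C1–C4, N5, C6–C9, C9a, primes for the second half, Ca–Ce for the pentamethylene chains) are used for all intermediates.
Assumption: the sense of induction in step 2 is not predicted; the phosphoramidite antipode that delivers the S monomer is the one used. C1 and C3, both α to the C2 ketone, are taken to be under thermodynamic control in step 11.

Step 1
Reactants: 1 (Z)-cyclooctene
Product: 2 rac-3-bromocyclooct-1-ene
Conditions: NBS (0.4 equiv relative to 1), AIBN (1 mol %), PhCF3, 80 °C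
Reagents that add atoms: N-bromosuccinimide, O=C1CCC(=O)N1Br
Why: Wohl–Ziegler radical allylic bromination: the symmetrical cyclooctenyl radical can give only the 3-bromide, formed as the racemate, and the excess of alkene keeps dibromide formation low.

Step 2
Reactants: 2 rac-3-bromocyclooct-1-ene; 3 (3-bromopropoxy)(tert-butyl)dimethylsilane (commercial)
Product: 5 tert-butyl{3-[(1S,2Z)-cyclooct-2-en-1-yl]propoxy}dimethylsilane, via silyloxypropylmagnesium bromide 4 (not isolated)
Conditions: 3, Mg, Et2O, rt; then slow addition to 2, CuBr·SMe2 (3 mol %), O,O'-[(S)-1,1'-binaphthalene-2,2'-diyl] N,N-bis[(S)-1-phenylethyl]phosphoramidite (3.3 mol %), CH2Cl2, −78 °C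
Reagents that add atoms: magnesium, [Mg] (carried by intermediate 4 only)
Why: Copper-catalysed asymmetric allylic alkylation of a racemic cyclic allylic bromide with a Grignard reagent, in which the chiral copper catalyst funnels both enantiomers of 2 to one product enantiomer (SN2 and SN2' attack on the symmetrical allyl unit give the same constitution); the phosphoramidite on copper sets the allylic stereocentre, the later C9, as S.

Step 3
Reactants: 5 tert-butyl{3-[(1S,2Z)-cyclooct-2-en-1-yl]propoxy}dimethylsilane
Product: 6 3-[(1S,2Z)-cyclooct-2-en-1-yl]propan-1-ol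
Conditions: (±)-camphor-10-sulfonic acid (10 mol %), MeOH, rt
Reagents that add atoms: none
Why: Acid-catalysed methanolysis (transetherification) of a primary silyl ether; the Z alkene and the stereocentre are inert to catalytic sulfonic acid in methanol at room temperature.

Step 4
Reactants: 6 3-[(1S,2Z)-cyclooct-2-en-1-yl]propan-1-ol
Product: 7 3-[(1S,2Z)-cyclooct-2-en-1-yl]propyl methanesulfonate
Conditions: MsCl, Et3N, CH2Cl2, 0 °C
Reagents that add atoms: methanesulfonyl chloride, CS(=O)(=O)Cl
Why: Sulfonylation of a primary alcohol to its mesylate (sulfonate ester formation), which leaves the remote stereocentre untouched.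

Step 5
Reactants: 7 3-[(1S,2Z)-cyclooct-2-en-1-yl]propyl methanesulfonate; 8 2-nitrobenzenesulfonamide (3 equiv)
Product: 9 N-{3-[(1S,2Z)-cyclooct-2-en-1-yl]propyl}-2-nitrobenzenesulfonamide
Conditions: K2CO3, DMF, 60 °C
Reagents that add atoms: none
Why: SN2 N-alkylation of the sulfonamide anion by a primary mesylate (Fukuyama-type sulfonamide alkylation); the excess of 8 suppresses dialkylation.

Step 6
Reactants: 9 N-{3-[(1S,2Z)-cyclooct-2-en-1-yl]propyl}-2-nitrobenzenesulfonamide (two molecules)
Product: 10 N,N'-{[(1S,2E,9S,10E)-cyclohexadeca-2,10-diene-1,9-diyl]di(propane-3,1-diyl)}bis(2-nitrobenzenesulfonamide)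
Conditions: second-generation Grubbs catalyst RuCl2(=CHPh)(H2IMes)(PCy3) (5 mol %), CH2Cl2 (3 mM in 9), 40 °C; ethyl vinyl ether quench; chromatography and recrystallisation
Reagents that add atoms: none
Why: Ring-opening/ring-closing metathesis cyclodimerisation: strain release opens the cyclooctene, the allylic substituent steers each metallacyclobutane so that the units join head to tail with E alkenes (the behaviour known from ring-opening metathesis polymerisation of 3-substituted cyclooctenes), and high dilution shifts the ring–chain equilibrium towards the smallest strain-free ring, the 16-membered dimer; no stereocentre is touched, and any R monomer should end mainly in the separable meso dimer, which should raise the enantiomeric purity of 10.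

Step 7
Reactants: 10 N,N'-{[(1S,2E,9S,10E)-cyclohexadeca-2,10-diene-1,9-diyl]di(propane-3,1-diyl)}bis(2-nitrobenzenesulfonamide)
Product: 11 dimethyl diester in which the 16-membered ring is fused at C9–C9a and C9'–C9a' to two N-(2-nitrophenylsulfonyl)piperidines (rings B) and carries CO2Me on C1 and C1'; (1R,9S,9aS) in each half
Conditions: PdCl2 (20 mol %), CuCl2 (6 equiv), NaOAc (6 equiv), CO (1 atm), MeOH–THF 3:1, rt
Reagents that add atoms: carbon monoxide, [C-]#[O+]; methanol, CO
Why: Divalent palladium binds each E alkene on the face away from its own C9 tether, the sulfonamide nitrogen (deprotonated by acetate) attacks C9a anti to the metal, the resulting C1–Pd bond inserts CO with retention, and methanolysis of the acylpalladium gives the ester and zerovalent palladium, which CuCl2 returns to PdCl2. The closest known reaction type is the intramolecular aminocarbonylation (Wacker-type aminopalladation with CO capture) of alkenyl sulfonamides, here run twice on one macrocycle. Each ring B closes in the 6-exo-trig mode, N5 to C9a, because the three-carbon tether from C9 could reach C1 only through a seven-membered endo closure. C9a is set by the existing C9 centre: in the reactive rotamer the C9–H bond lies in the alkene plane (least allylic strain), the tether and the macrocyclic chain Ca stand on opposite faces, and nitrogen therefore arrives syn to its tether and anti to Ca, which gives the trans-2,3-disubstituted piperidine; C1 is set relative to C9a by anti aminopalladation followed by retentive CO insertion across the E alkene. The step needs regioselectivity (secured by tether length), facial selectivity (secured by the C9 centre), CO insertion faster than β-hydride elimination (CO atmosphere and chloride-rich medium) and reaction at both alkenes, which the twofold symmetry makes equivalent so that a single diester should result.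

Step 8
Reactants: 11 bis[N-(2-nitrophenylsulfonyl)piperidine] dimethyl diester
Product: 13 bis(N-Boc-piperidine) dimethyl diester, (1R,9S,9aS) in each half, via free bis(piperidine) diester 12 (not isolated)
Conditions: PhSH, K2CO3, DMF, rt; then Boc2O, 40 °C
Reagents that add atoms: di-tert-butyl dicarbonate, CC(C)(C)OC(=O)OC(=O)OC(C)(C)C
Why: Fukuyama deprotection: thiophenolate adds ipso to the 2-nitroarene (Meisenheimer complex) and releases the amine with loss of SO2 under conditions that leave the methyl esters and all stereocentres alone, and the hindered secondary amines of 12 are then capped as tert-butyl carbamates so that the later magnesium reagents cannot close a β-lactam.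

Step 9
Reactants: 13 bis(N-Boc-piperidine) dimethyl diester
Product: 14 bis(N-Boc-piperidine) bis(N-methoxy-N-methylamide), the amide carbon C2 on each C1; (1R,9S,9aS) in each half
Conditions: MeNH(OMe)·HCl, iPrMgCl, THF, −20 → 0 °C
Reagents that add atoms: N,O-dimethylhydroxylamine hydrochloride, CNOC.Cl
Why: Weinreb amide formation by aminolysis of the ester with the chloromagnesium amide of N,O-dimethylhydroxylamine; possible epimerisation at C1 is without consequence because C1 is equilibrated in step 11.

Step 10
Reactants: 14 bis(N-Boc-piperidine) bis(N-methoxy-N-methylamide); 15 isopropenylmagnesium bromide (commercial THF solution)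
Product: 16 bis(N-Boc-piperidine) bis(isopropenyl ketone), C1–C(=O)–C(CH3)=CH2 in each half; (1R,9S,9aS) in each half
Conditions: THF, −20 → 0 °C; inverse quench into cold aq. NH4Cl
Reagents that add atoms: none
Why: Weinreb ketone synthesis: the five-membered magnesium chelate of the tetrahedral adduct survives until the quench, so a single alkenyl group is delivered and the isopropenyl ketone appears only on work-up, where the inverse cold quench keeps the freed N,O-dimethylhydroxylamine from adding to it.

Step 11
Reactants: 16 bis(N-Boc-piperidine) bis(isopropenyl ketone)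
Product: 18 target, (1R,3R,9S,9aS) in each half, via bis(amino enone) 17 (not isolated)
Conditions: TFA, CH2Cl2, 0 °C; evaporate; K2CO3, MeOH, rt → 40 °C
Reagents that add atoms: none
Why: Acidolysis of the carbamates gives 17 as its bis(trifluoroacetate), and on neutralisation intramolecular 6-endo-trig aza-Michael addition of each N5 to the CH2 terminus of its isopropenyl ketone closes the rings A, after which carbonate in methanol equilibrates C1 and C3, both α to C2, by enolisation, C3 being set by this thermodynamic control in favour of the trans-fused quinolizidinone with equatorial C3 methyl, axial C1 chain and equatorial C9 chain, the arrangement that avoids the peri clash between the C1 and C9 chains.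

**Compound list**

1 | (Z)-cyclooctene | C1CCC/C=C\CC1 | starting material
2 | rac-3-bromocyclooct-1-ene | BrC1/C=C\CCCCC1 | intermediate
3 | (3-bromopropoxy)(tert-butyl)dimethylsilane | CC(C)(C)[Si](C)(C)OCCCBr | starting material
4 | [3-(tert-butyldimethylsilyloxy)propyl]magnesium bromide | CC(C)(C)[Si](C)(C)OCCC[Mg]Br | intermediate
5 | tert-butyl{3-[(1S,2Z)-cyclooct-2-en-1-yl]propoxy}dimethylsilane | CC(C)(C)[Si](C)(C)OCCC[C@H]1/C=C\CCCCC1 | intermediate
6 | 3-[(1S,2Z)-cyclooct-2-en-1-yl]propan-1-ol | OCCC[C@H]1/C=C\CCCCC1 | intermediate
7 | 3-[(1S,2Z)-cyclooct-2-en-1-yl]propyl methanesulfonate | CS(=O)(=O)OCCC[C@H]1/C=C\CCCCC1 | intermediate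
8 | 2-nitrobenzenesulfonamide | NS(=O)(=O)c1ccccc1[N+](=O)[O-] | starting material
9 | N-{3-[(1S,2Z)-cyclooct-2-en-1-yl]propyl}-2-nitrobenzenesulfonamide | O=S(=O)(NCCC[C@H]1/C=C\CCCCC1)c1ccccc1[N+](=O)[O-] | intermediate
10 | N,N'-{[(1S,2E,9S,10E)-cyclohexadeca-2,10-diene-1,9-diyl]di(propane-3,1-diyl)}bis(2-nitrobenzenesulfonamide) | C1CCCC/C=C/[C@H](CCCNS(=O)(=O)c2ccccc2[N+](=O)[O-])CCCCC/C=C/[C@@H]1CCCNS(=O)(=O)c1ccccc1[N+](=O)[O-] | intermediate
11 | bis[N-(2-nitrophenylsulfonyl)piperidine] dimethyl diester (rings B closed, CO2Me on C1 and C1'; (1R,9S,9aS) in each half) | C1CCCC[C@@H](C(=O)OC)[C@H]2N(S(=O)(=O)c3ccccc3[N+](=O)[O-])CCC[C@@H]2CCCCC[C@@H](C(=O)OC)[C@H]4N(S(=O)(=O)c3ccccc3[N+](=O)[O-])CCC[C@@H]41 | intermediate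
12 | free bis(piperidine) dimethyl diester ((1R,9S,9aS) in each half) | C1CCCC[C@@H](C(=O)OC)[C@H]2NCCC[C@@H]2CCCCC[C@@H](C(=O)OC)[C@H]4NCCC[C@@H]41 | intermediate
13 | bis(N-Boc-piperidine) dimethyl diester ((1R,9S,9aS) in each half) | C1CCCC[C@@H](C(=O)OC)[C@H]2N(C(=O)OC(C)(C)C)CCC[C@@H]2CCCCC[C@@H](C(=O)OC)[C@H]4N(C(=O)OC(C)(C)C)CCC[C@@H]41 | intermediate
14 | bis(N-Boc-piperidine) bis(N-methoxy-N-methylamide) ((1R,9S,9aS) in each half) | C1CCCC[C@@H](C(=O)N(C)OC)[C@H]2N(C(=O)OC(C)(C)C)CCC[C@@H]2CCCCC[C@@H](C(=O)N(C)OC)[C@H]4N(C(=O)OC(C)(C)C)CCC[C@@H]41 | intermediate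
15 | isopropenylmagnesium bromide | CC(=C)[Mg]Br | starting material
16 | bis(N-Boc-piperidine) bis(isopropenyl ketone) ((1R,9S,9aS) in each half) | C1CCCC[C@@H](C(=O)C(C)=C)[C@H]2N(C(=O)OC(C)(C)C)CCC[C@@H]2CCCCC[C@@H](C(=O)C(C)=C)[C@H]4N(C(=O)OC(C)(C)C)CCC[C@@H]41 | intermediate
17 | bis(amino enone): free bis(piperidine) bis(isopropenyl ketone), formed as its bis(trifluoroacetate) ((1R,9S,9aS) in each half) | C1CCCC[C@@H](C(=O)C(C)=C)[C@H]2NCCC[C@@H]2CCCCC[C@@H](C(=O)C(C)=C)[C@H]4NCCC[C@@H]41 | intermediate
18 | CNP0268544.9, bis(quinolizidin-2-one) macrocycle, (1R,3R,9S,9aS) in each half | C[C@@H]1CN2CCC[C@@H]3CCCCC[C@H]4C(=O)[C@H](C)CN5CCC[C@H](CCCCC[C@@H](C1=O)[C@H]32)[C@@H]45 | target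

**Step count and risks**

Total step count: 11. Longest linear sequence: 11 steps (1 to 18).

The three steps most likely to fail are steps 7, 6 and 2.

Step 7. Nitrogen may attack the wrong face of C9a relative to C9, giving the cis-2,3-piperidine in one or both halves. The unstrained internal alkenes may be activated only slowly. β-Hydride elimination or chloride capture at C1 may outrun CO insertion, and the second ring closure may stall. Fallback: from 10, the two ring closures are done first with stoichiometric mercury and the carbon is brought in afterwards. Hg(OCOCF3)2 in MeNO2 at 0 °C to rt (intramolecular amidomercuration of the alkenyl sulfonamides, anti addition, reversible so that the piperidine can settle), followed by NaCl work-up, should give the bis(chloromercurio) bis(piperidine) F1. F1 is then carbonylated with PdCl2 (catalytic), CuCl2 and LiCl under CO in MeOH (transmetallation of the alkylmercury chloride to palladium with retention, CO insertion, methanolysis), which comes back to the route at 11.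

Step 6. The ring–chain equilibrium may deliver trimer and higher cyclic or linear oligomers instead of the 16-membered dimer, head-to-head junctions may slip in, and Z alkenes may persist. Fallback: from alcohol 6, the dimerisation is made intramolecular by a temporary silicon tether. Two molecules of 6 are joined with iPr2SiCl2 and imidazole in DMF to the bis(alkoxy)silane F2. The second-generation Grubbs catalyst at 1 mM in CH2Cl2 then runs the same ring-opening/ring-closing metathesis within one molecule and should give the silicon-bridged 16-membered (E,E)-diene F3. TBAF in THF removes the tether to give the diol F4, MsCl/Et3N gives the dimesylate F5, and an excess of 8 with K2CO3 in DMF at 60 °C comes back to the route at 10.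

Step 2. Enantioselection may be poor on the eight-membered allylic bromide, and Wurtz-type coupling of the bromide may compete. Fallback: from Grignard reagent 4, the stereocentre is set by conjugate addition instead of allylic substitution. Copper-catalysed asymmetric 1,4-addition of 4 to purchased cyclooct-2-en-1-one F6 (CuBr·SMe2, the 1-[2-(diphenylphosphino)ferrocenyl]ethyldicyclohexylphosphine (Josiphos) enantiomer that delivers the drawn configuration, tBuOMe, −75 °C) is followed by trapping of the magnesium enolate with N-(5-chloropyridin-2-yl)bis(trifluoromethanesulfonyl)imide. This gives the enol triflate F7, whose alkene lies regiospecifically next to the new stereocentre. Reduction of the triflate with Pd(OAc)2, PPh3, HCO2H and Bu3N in DMF at 60 °C comes back to the route at 5.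

**Further compounds**

F1 | step 7 | bis(chloromercurio) bis[N-(2-nitrophenylsulfonyl)piperidine], HgCl on C1 and C1' in place of CO2Me of 11 | C1CCCC[C@@H]([Hg]Cl)[C@H]2N(S(=O)(=O)c3ccccc3[N+](=O)[O-])CCC[C@@H]2CCCCC[C@@H]([Hg]Cl)[C@H]4N(S(=O)(=O)c3ccccc3[N+](=O)[O-])CCC[C@@H]41
F2 | step 6 | bis{3-[(1S,2Z)-cyclooct-2-en-1-yl]propoxy}di(propan-2-yl)silane | CC(C)[Si](OCCC[C@H]1/C=C\CCCCC1)(OCCC[C@H]1/C=C\CCCCC1)C(C)C
F3 | step 6 | (1S,2E,9S,10E)-cyclohexadeca-2,10-diene bridged from C1 to C9 by (CH2)3–O–Si(iPr)2–O–(CH2)3 | C1CCCC/C=C/[C@H](CCCO[Si](C(C)C)(C(C)C)OCCC2)CCCCC/C=C/[C@@H]12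
F4 | step 6 | 3,3'-[(1S,2E,9S,10E)-cyclohexadeca-2,10-diene-1,9-diyl]di(propan-1-ol) | C1CCCC/C=C/[C@H](CCCO)CCCCC/C=C/[C@@H]1CCCO
F5 | step 6 | [(1S,2E,9S,10E)-cyclohexadeca-2,10-diene-1,9-diyl]di(propane-3,1-diyl) dimethanesulfonate | C1CCCC/C=C/[C@H](CCCOS(C)(=O)=O)CCCCC/C=C/[C@@H]1CCCOS(C)(=O)=O
F6 | step 2 | (Z)-cyclooct-2-en-1-one, bought in | O=C1/C=C\CCCCC1
F7 | step 2 | (3S)-3-[3-(tert-butyldimethylsilyloxy)propyl]cyclooct-1-en-1-yl trifluoromethanesulfonate | CC(C)(C)[Si](C)(C)OCCC[C@H]1/C=C(OS(=O)(=O)C(F)(F)F)\CCCCC1
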